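**Retrosynthetic overview**

1. Rings: A = terminal 3,5-dihydroxyphenyl; B–C–D = ether-linked chain; E–F and G–H = biaryl arms on D; I–J = biaryl arm on B. The strategy rests on this feature: in rings C, E, G and I the carbon bonded to the ether oxygen of the preceding ring (C-1) lies between two hydroxyl-bearing carbons (C-2, C-6), eight hydroxyls in all. Rings B and D carry the same 1,2,3-trioxygen triad as ethers.
2. Each triad is read as a former 2-fluoroisophthalaldehyde: the two formyl groups first activate C–F for phenoxide attack, then become the flanking oxygens by Dakin oxidation. Target 29 ⇐ sixteen O-demethylations ⇐ octaphenol 28 ⇐ eightfold Dakin ⇐ octa-aldehyde 26.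
3. 26 ⇐ fluoride displacement joining phenol 25 (rings A, B, I, J) to aryl fluoride 20 (rings C to H). Rings B and D are made one generation earlier by the same displacement/Dakin pair from fluoro dialdehyde 13.
4. All fluoro dialdehydes (arm 11, core 13, masked ring C phenol 15) derive from 2-bromo-4-fluoroanisole 1 by two lithiation–formylations beside fluorine. The bromine is either used for the Suzuki biaryl bond (11) or removed (13).
5. No ring is built. The ten purchased benzene rings are joined in the order: E–F, G–H, I–J biaryls; C–D; D–E and D–G; A–B; B–I; B–C.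

Key step: step 16

Remark: the target has no stereocentre, and because rings F, H and J are symmetric about their biaryl axes no atropisomers arise; all structures are drawn without stereodescriptors.

**Route**

Step 1
Reactants: 1 2-bromo-4-fluoroanisole
Product: 4 2-bromo-6-fluoro-3-methoxybenzaldehyde, via aryllithium 2 (not isolated), via lithium aminoalkoxide 3 (not isolated)
Conditions: LiN(iPr)2 (LDA, 1.1 equiv), THF, −78 °C; then DMF, −78 to −20 °C; then H2O
Reagents that add atoms: N,N-dimethylformamide (DMF), CN(C)C=O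
Why: Directed ortho-lithiation followed by DMF formylation: the proton between bromine and fluorine is the most acidic one of 1, the amide base removes it at −78 °C without bromine–lithium exchange or aryne formation, and the aminoalkoxide 3 releases the aldehyde only on aqueous quench.

Step 2
Reactants: 4 2-bromo-6-fluoro-3-methoxybenzaldehyde
Product: 5 2-bromo-3-(dimethoxymethyl)-4-fluoro-1-methoxybenzene
Conditions: HC(OMe)3, MeOH, p-TsOH (cat.), 60 °C
Reagents that add atoms: trimethyl orthoformate, COC(OC)OC; methanol, CO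
Why: Acid-catalysed acetalisation, driven by the orthoformate as water scavenger, masks the formyl group, which the amide base of step 3 would otherwise attack.

Step 3
Reactants: 5 2-bromo-3-(dimethoxymethyl)-4-fluoro-1-methoxybenzene
Product: 8 4-bromo-3-(dimethoxymethyl)-2-fluoro-5-methoxybenzaldehyde, via aryllithium 6 (not isolated), via lithium aminoalkoxide 7 (not isolated)
Conditions: LiN(iPr)2 (LDA, 1.2 equiv), THF, −78 °C; then DMF, −78 to −20 °C; then H2O (neutral work-up)
Reagents that add atoms: N,N-dimethylformamide (DMF), CN(C)C=O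
Why: Second directed ortho-lithiation/DMF formylation: the only C–H left beside fluorine (also para to bromine) is far more acidic than the one beside methoxy, and the neutral quench keeps the acetal so that the fluoride of 8 stays only weakly activated during the palladium steps.

Step 4
Reactants: 8 4-bromo-3-(dimethoxymethyl)-2-fluoro-5-methoxybenzaldehyde; 9 2,4,6-trimethoxyphenylboronic acid (2 equiv)
Product: 11 2-fluoro-5-methoxy-4-(2,4,6-trimethoxyphenyl)isophthalaldehyde, via biaryl acetal 10 (not isolated)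
Conditions: Pd(OAc)2 (5 mol %), 2-dicyclohexylphosphino-2',6'-dimethoxybiphenyl (SPhos, 10 mol %), K3PO4, toluene/H2O, 90 °C; then 1 M HCl, THF, rt
Reagents that add atoms: water, O
Why: Suzuki–Miyaura coupling with an SPhos-ligated zerovalent palladium catalyst, a system known to form tetra-ortho-substituted biaryls fast enough to outrun protodeboronation of the electron-rich boronic acid (used in excess), followed by mild acid hydrolysis of the dimethyl acetal.

Step 5
Reactants: 8 4-bromo-3-(dimethoxymethyl)-2-fluoro-5-methoxybenzaldehyde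
Product: 13 2-fluoro-5-methoxyisophthalaldehyde, via acetal aldehyde 12 (not isolated)
Conditions: Pd(OAc)2 (3 mol %), SPhos (6 mol %), HCO2Na, DMF, 80 °C; then 1 M HCl, THF, rt
Reagents that add atoms: water, O
Why: Palladium-catalysed transfer hydrodehalogenation, in which formate delivers hydride to the arylpalladium bromide and leaves the aldehyde and the C–F bond alone, followed by acetal hydrolysis; the two formyl groups of 13 are thereby placed beside fluorine without regiochemical doubt.

Step 6
Reactants: 13 2-fluoro-5-methoxyisophthalaldehyde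
Product: 14 2-fluoro-5-hydroxyisophthalaldehyde
Conditions: BBr3 (2.5 equiv), CH2Cl2, −78 to 0 °C; then H2O
Reagents that add atoms: none
Why: Lewis-acid cleavage of the aryl methyl ether by BBr3 (bromide attacks the methyl group of the boron-complexed ether), a standard demethylation of methoxybenzaldehydes that leaves the formyl groups and the aryl fluoride intact after hydrolytic work-up.

Step 7
Reactants: 14 2-fluoro-5-hydroxyisophthalaldehyde
Product: 15 4-fluoro-3,5-bis(dimethoxymethyl)phenol
Conditions: HC(OMe)3, MeOH, p-TsOH (cat.), rt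
Reagents that add atoms: trimethyl orthoformate, COC(OC)OC; methanol, CO
Why: Acetalisation turns both π-acceptors into sp3 carbons, so the fluoride of 15 is no longer activated and its phenoxide can serve as a nucleophile in step 8 without attacking itself.

Step 8
Reactants: 15 4-fluoro-3,5-bis(dimethoxymethyl)phenol; 13 2-fluoro-5-methoxyisophthalaldehyde
Product: 16 2-[4-fluoro-3,5-bis(dimethoxymethyl)phenoxy]-5-methoxyisophthalaldehyde (rings C and D joined)
Conditions: K2CO3, DMF, 60 °C, argon
Reagents that add atoms: none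
Why: Nucleophilic aromatic substitution (addition–elimination): the two ortho formyl groups of 13 stabilise the Meisenheimer adduct at the C–F carbon, whereas the acetal-flanked fluoride of 15 is inert.

Step 9
Reactants: 16 2-[4-fluoro-3,5-bis(dimethoxymethyl)phenoxy]-5-methoxyisophthalaldehyde
Product: 18 2-[4-fluoro-3,5-bis(dimethoxymethyl)phenoxy]-5-methoxybenzene-1,3-diol, via bis-formate 17 (not isolated)
Conditions: mCPBA (2.5 equiv), Na2HPO4, CH2Cl2, 0 °C to rt; aqueous reductive work-up; then K2CO3 (cat.), MeOH, rt, argon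
Reagents that add atoms: 3-chloroperbenzoic acid (mCPBA), OOC(=O)c1cccc(Cl)c1
Why: Dakin-type Baeyer–Villiger oxidation: the peracid adds to each formyl group, the aryl carbon ortho to the aryloxy donor migrates to oxygen, and the formates are methanolysed after the peracid has been removed; the phosphate buffer keeps the dimethyl acetals of ring C intact.

Step 10
Reactants: 18 2-[4-fluoro-3,5-bis(dimethoxymethyl)phenoxy]-5-methoxybenzene-1,3-diol; 11 2-fluoro-5-methoxy-4-(2,4,6-trimethoxyphenyl)isophthalaldehyde (2.4 equiv)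
Product: 19 1,3-bis[2,6-diformyl-4-methoxy-3-(2,4,6-trimethoxyphenyl)phenoxy]-2-[4-fluoro-3,5-bis(dimethoxymethyl)phenoxy]-5-methoxybenzene (rings C to H; tetra-aldehyde)
Conditions: Cs2CO3, DMF, 50 °C, argon
Reagents that add atoms: none
Why: Twofold nucleophilic aromatic substitution of the ring D diphenoxide at the doubly formyl-activated C–F carbon of 11; fluoride is a much better leaving group in this mechanism than the aryloxides already in place, so the ethers should not exchange.

Step 11
Reactants: 19 tetra-aldehyde bis-acetal (rings C to H)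
Product: 20 1,3-bis[2,6-diformyl-4-methoxy-3-(2,4,6-trimethoxyphenyl)phenoxy]-2-(4-fluoro-3,5-diformylphenoxy)-5-methoxybenzene (hexa-aldehyde aryl fluoride)
Conditions: 1 M HCl, THF/H2O, rt
Reagents that add atoms: water, O
Why: Acid-catalysed acetal hydrolysis unmasks the two formyl groups that activate the ring C fluoride; dilute aqueous acid at room temperature does not touch diaryl ethers and is too weak to condense the aldehydes with the trimethoxyphenyl rings.

Step 12
Reactants: 21 3,5-dimethoxyphenol; 13 2-fluoro-5-methoxyisophthalaldehyde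
Product: 22 2-(3,5-dimethoxyphenoxy)-5-methoxyisophthalaldehyde (rings A and B joined)
Conditions: K2CO3, DMF, 60 °C, argon
Reagents that add atoms: none
Why: Nucleophilic aromatic substitution of the phenoxide oxygen at the C–F carbon flanked by two formyl groups, the same addition–elimination as in step 8.

Step 13
Reactants: 22 2-(3,5-dimethoxyphenoxy)-5-methoxyisophthalaldehyde
Product: 24 2-(3,5-dimethoxyphenoxy)-5-methoxybenzene-1,3-diol, via bis-formate 23 (not isolated)
Conditions: mCPBA (2.5 equiv), CH2Cl2, 0 °C to rt; aqueous reductive work-up; then K2CO3 (cat.), MeOH, rt, argon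
Reagents that add atoms: 3-chloroperbenzoic acid (mCPBA), OOC(=O)c1cccc(Cl)c1
Why: Dakin-type Baeyer–Villiger oxidation in which the ortho aryloxy group directs aryl migration in both formyl groups; the electron-rich ring A is spared because formyl oxidation is faster than arene oxidation at 0 °C, and the diol is released only after the oxidant is gone.

Step 14
Reactants: 24 2-(3,5-dimethoxyphenoxy)-5-methoxybenzene-1,3-diol (3 equiv); 11 2-fluoro-5-methoxy-4-(2,4,6-trimethoxyphenyl)isophthalaldehyde (1 equiv)
Product: 25 2-[2-(3,5-dimethoxyphenoxy)-3-hydroxy-5-methoxyphenoxy]-5-methoxy-4-(2,4,6-trimethoxyphenyl)isophthalaldehyde (rings A, B, I, J; one free phenol on ring B)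
Conditions: Cs2CO3 (1 equiv), DMF, rt to 40 °C, argon
Reagents that add atoms: none
Why: Nucleophilic aromatic substitution run with the symmetric diol in excess, so that the statistically favoured product is the mono-ether (the two hydroxyls of 24 are equivalent, so only one mono-ether exists); the surplus 24 should be recoverable.

Step 15
Reactants: 25 phenol of rings A, B, I, J; 20 hexa-aldehyde aryl fluoride (rings C to H)
Product: 26 octa-aldehyde decamer, in which the free phenol oxygen of 25 is bonded to the former C–F carbon of ring C of 20 (two formyl groups on each of rings C, E, G, I)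
Conditions: Cs2CO3, DMF, 40 to 50 °C, argon
Reagents that add atoms: none
Why: Nucleophilic aromatic substitution of the phenoxide of 25 at the only C–F carbon of 20, activated by two ortho formyl groups; it completes the carbon–oxygen skeleton and leaves all eight formyl groups on rings C, E, G and I.

Step 16
Reactants: 26 octa-aldehyde decamer
Product: 28 octaphenol hexadecamethyl ether, via octaformate 27 (not isolated)
Conditions: mCPBA (12 equiv), CH2Cl2, 0 °C to rt; aqueous reductive work-up; then K2CO3 (cat.), MeOH/THF, rt, argon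
Reagents that add atoms: 3-chloroperbenzoic acid (mCPBA), OOC(=O)c1cccc(Cl)c1
Why: The peracid adds to each of the eight formyl carbons, and in every adduct the aryl carbon, which is ortho to a diaryl ether oxygen, migrates to oxygen with loss of 3-chlorobenzoate to give octaformate 27; catalytic carbonate in methanol then transfers the eight formyl groups to the solvent. The closest known reaction is the Dakin (Baeyer–Villiger) oxidation of ortho-alkoxy and ortho-aryloxy benzaldehydes with a peracid, applied here eight times to one molecule. No ring is closed and no stereocentre is created; eight aryl C–O bonds are formed and the eight formyl carbons are lost. The step needs aryl migration to beat hydride migration (which would give carboxylic acids) and formyl oxidation to beat attack on the methoxylated rings A, F, H and J; the first is secured by the ortho aryloxy donor on every migrating carbon, the second by low temperature and a limited excess of oxidant. Each ring becomes richer once its first formyl group is replaced by formyloxy, so its second formyl group should react faster, and the phenols are released only after the peracid has been destroyed.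

Step 17
Reactants: 28 octaphenol hexadecamethyl ether
Product: 29 CNP0294555.0 (target; all sixteen methyl ethers of 28 replaced by hydroxyl)
Conditions: BBr3 (40 equiv), CH2Cl2, −78 °C to rt, argon; then H2O; reversed-phase purification under argon
Reagents that add atoms: none
Why: Exhaustive cleavage of the sixteen aryl methyl ethers by BBr3 (SN2 attack of bromide on each boron-complexed O–CH3); the diaryl ethers offer no sp3 carbon for this attack and survive, and aqueous work-up under argon releases the free polyphenol.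

**Compound list**

1 | 2-bromo-4-fluoroanisole | COc1ccc(F)cc1Br | starting material
2 | (2-bromo-6-fluoro-3-methoxyphenyl)lithium | COc1ccc(F)c([Li])c1Br | intermediate
3 | lithium (2-bromo-6-fluoro-3-methoxyphenyl)(dimethylamino)methanolate | COc1ccc(F)c(C(O[Li])N(C)C)c1Br | intermediate
4 | 2-bromo-6-fluoro-3-methoxybenzaldehyde | COc1ccc(F)c(C=O)c1Br | intermediate
5 | 2-bromo-3-(dimethoxymethyl)-4-fluoro-1-methoxybenzene | COc1ccc(F)c(C(OC)OC)c1Br | intermediate
6 | [4-bromo-3-(dimethoxymethyl)-2-fluoro-5-methoxyphenyl]lithium | COc1cc([Li])c(F)c(C(OC)OC)c1Br | intermediate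
7 | lithium [4-bromo-3-(dimethoxymethyl)-2-fluoro-5-methoxyphenyl](dimethylamino)methanolate | COc1cc(C(O[Li])N(C)C)c(F)c(C(OC)OC)c1Br | intermediate
8 | 4-bromo-3-(dimethoxymethyl)-2-fluoro-5-methoxybenzaldehyde | COc1cc(C=O)c(F)c(C(OC)OC)c1Br | intermediate
9 | 2,4,6-trimethoxyphenylboronic acid | COc1cc(OC)c(B(O)O)c(OC)c1 | starting material
10 | 3-(dimethoxymethyl)-2-fluoro-5-methoxy-4-(2,4,6-trimethoxyphenyl)benzaldehyde | COc1cc(C=O)c(F)c(C(OC)OC)c1-c1c(OC)cc(OC)cc1OC | intermediate
11 | 2-fluoro-5-methoxy-4-(2,4,6-trimethoxyphenyl)isophthalaldehyde (arm fluoride) | COc1cc(C=O)c(F)c(C=O)c1-c1c(OC)cc(OC)cc1OC | intermediate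
12 | 3-(dimethoxymethyl)-2-fluoro-5-methoxybenzaldehyde | COc1cc(C=O)c(F)c(C(OC)OC)c1 | intermediate
13 | 2-fluoro-5-methoxyisophthalaldehyde | COc1cc(C=O)c(F)c(C=O)c1 | intermediate
14 | 2-fluoro-5-hydroxyisophthalaldehyde | Oc1cc(C=O)c(F)c(C=O)c1 | intermediate
15 | 4-fluoro-3,5-bis(dimethoxymethyl)phenol | Oc1cc(C(OC)OC)c(F)c(C(OC)OC)c1 | intermediate
16 | 2-[4-fluoro-3,5-bis(dimethoxymethyl)phenoxy]-5-methoxyisophthalaldehyde | COc1cc(C=O)c(Oc2cc(C(OC)OC)c(F)c(C(OC)OC)c2)c(C=O)c1 | intermediate
17 | 2-[4-fluoro-3,5-bis(dimethoxymethyl)phenoxy]-5-methoxy-1,3-phenylene diformate | COc1cc(OC=O)c(Oc2cc(C(OC)OC)c(F)c(C(OC)OC)c2)c(OC=O)c1 | intermediate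
18 | 2-[4-fluoro-3,5-bis(dimethoxymethyl)phenoxy]-5-methoxybenzene-1,3-diol | COc1cc(O)c(Oc2cc(C(OC)OC)c(F)c(C(OC)OC)c2)c(O)c1 | intermediate
19 | 1,3-bis[2,6-diformyl-4-methoxy-3-(2,4,6-trimethoxyphenyl)phenoxy]-2-[4-fluoro-3,5-bis(dimethoxymethyl)phenoxy]-5-methoxybenzene | COc1cc(Oc2c(C=O)cc(OC)c(-c3c(OC)cc(OC)cc3OC)c2C=O)c(Oc2cc(C(OC)OC)c(F)c(C(OC)OC)c2)c(Oc2c(C=O)cc(OC)c(-c3c(OC)cc(OC)cc3OC)c2C=O)c1 | intermediate
20 | 1,3-bis[2,6-diformyl-4-methoxy-3-(2,4,6-trimethoxyphenyl)phenoxy]-2-(4-fluoro-3,5-diformylphenoxy)-5-methoxybenzene | COc1cc(Oc2c(C=O)cc(OC)c(-c3c(OC)cc(OC)cc3OC)c2C=O)c(Oc2cc(C=O)c(F)c(C=O)c2)c(Oc2c(C=O)cc(OC)c(-c3c(OC)cc(OC)cc3OC)c2C=O)c1 | intermediate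
21 | 3,5-dimethoxyphenol | COc1cc(O)cc(OC)c1 | starting material
22 | 2-(3,5-dimethoxyphenoxy)-5-methoxyisophthalaldehyde | COc1cc(OC)cc(Oc2c(C=O)cc(OC)cc2C=O)c1 | intermediate
23 | 2-(3,5-dimethoxyphenoxy)-5-methoxy-1,3-phenylene diformate | COc1cc(OC)cc(Oc2c(OC=O)cc(OC)cc2OC=O)c1 | intermediate
24 | 2-(3,5-dimethoxyphenoxy)-5-methoxybenzene-1,3-diol | COc1cc(OC)cc(Oc2c(O)cc(OC)cc2O)c1 | intermediate
25 | 2-[2-(3,5-dimethoxyphenoxy)-3-hydroxy-5-methoxyphenoxy]-5-methoxy-4-(2,4,6-trimethoxyphenyl)isophthalaldehyde | COc1cc(OC)cc(Oc2c(O)cc(OC)cc2Oc2c(C=O)cc(OC)c(-c3c(OC)cc(OC)cc3OC)c2C=O)c1 | intermediate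
26 | octa-aldehyde decamer (two formyl groups on each of rings C, E, G, I; sixteen methyl ethers) | COc1cc(OC)cc(Oc2c(Oc3c(C=O)cc(Oc4c(Oc5c(C=O)cc(OC)c(-c6c(OC)cc(OC)cc6OC)c5C=O)cc(OC)cc4Oc4c(C=O)cc(OC)c(-c5c(OC)cc(OC)cc5OC)c4C=O)cc3C=O)cc(OC)cc2Oc2c(C=O)cc(OC)c(-c3c(OC)cc(OC)cc3OC)c2C=O)c1 | intermediate
27 | octaformate (each formyl group of 26 replaced by formyloxy) | COc1cc(OC)cc(Oc2c(Oc3c(OC=O)cc(Oc4c(Oc5c(OC=O)cc(OC)c(-c6c(OC)cc(OC)cc6OC)c5OC=O)cc(OC)cc4Oc4c(OC=O)cc(OC)c(-c5c(OC)cc(OC)cc5OC)c4OC=O)cc3OC=O)cc(OC)cc2Oc2c(OC=O)cc(OC)c(-c3c(OC)cc(OC)cc3OC)c2OC=O)c1 | intermediate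
28 | octaphenol hexadecamethyl ether (each formyl group of 26 replaced by hydroxyl) | COc1cc(OC)cc(Oc2c(Oc3c(O)cc(Oc4c(Oc5c(O)cc(OC)c(-c6c(OC)cc(OC)cc6OC)c5O)cc(OC)cc4Oc4c(O)cc(OC)c(-c5c(OC)cc(OC)cc5OC)c4O)cc3O)cc(OC)cc2Oc2c(O)cc(OC)c(-c3c(OC)cc(OC)cc3OC)c2O)c1 | intermediate
29 | CNP0294555.0 (fully hydroxylated decamer) | Oc1cc(O)cc(Oc2c(Oc3c(O)cc(Oc4c(Oc5c(O)cc(O)c(-c6c(O)cc(O)cc6O)c5O)cc(O)cc4Oc4c(O)cc(O)c(-c5c(O)cc(O)cc5O)c4O)cc3O)cc(O)cc2Oc2c(O)cc(O)c(-c3c(O)cc(O)cc3O)c2O)c1 | target

**Step count and risks**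

Total step count: 17. Longest linear sequence: 13 steps (steps 1, 2, 3, 5, 6, 7, 8, 9, 10, 11, 15, 16, 17).

Steps most likely to fail:

1. Step 16 (eightfold Dakin oxidation). The oxidation may stall at mixed aldehyde/formate stages, hydride migration may compete at the more hindered formyl groups next to the biaryl axes, or the peracid may begin to attack the methoxylated rings before all eight formyl groups are consumed. Fallback: the oxidation is split into two fourfold operations, so that each substrate carries fewer formyl groups and the first set of phenols is capped before the second oxidation. It sets out from tetra-aldehyde 19 (and uses phenol 25) and rejoins the route at target 29.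
   - Buffered mCPBA on 19 should give the tetraformate F1, and K2CO3/MeOH then the tetraphenol F2.
   - MeI/K2CO3 in DMF should cap the four hydroxyls as the tetramethyl ether F3.
   - 1 M HCl in THF should unmask the ring C fluoro dialdehyde F4.
   - Cs2CO3/DMF should join F4 to phenol 25, giving the tetra-aldehyde F5 with formyl groups on rings C and I only.
   - A second fourfold Dakin oxidation should give the tetraformate F6 and, after methanolysis, the tetraphenol F7.
   - BBr3 then removes the twenty methyl ethers of F7 to give 29.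

2. Step 4 (Suzuki–Miyaura coupling to the tetra-ortho-substituted biaryl). Protodeboronation of the electron-rich boronic acid under aqueous base may outrun the slow transmetalation at the doubly ortho-substituted arylpalladium intermediate. Fallback: a Negishi coupling, which needs no aqueous base. It sets out from bromide 8 and rejoins the route at biaryl acetal 10, which is hydrolysed to 11 as in step 4. Commercial 1,3,5-trimethoxybenzene is lithiated with n-butyllithium in THF at 0 °C to 2,4,6-trimethoxyphenyllithium F8, transmetalated with ZnCl2 to (2,4,6-trimethoxyphenyl)zinc chloride F9, and coupled with 8 using Pd(OAc)2/SPhos in THF at 50 °C.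

3. Step 15 (union of the two large fragments). The displacement joins two bulky partners in equal amounts at a phenoxide flanked by an aryloxy group; it may be slow, and on prolonged heating aryloxide exchange at the formyl-activated ether carbons could scramble the skeleton. Fallback: the order of arylation of ring B is reversed, so that the hindered last displacement uses the small fluoride 11 in excess. It sets out from diol 24 and aryl fluoride 20 and rejoins the route at 26. Excess 24 is arylated once by 20 (Cs2CO3, DMF, rt) to give the hexa-aldehyde phenol F10, which is then treated with excess 11 (Cs2CO3, DMF, 50 °C).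

Further compounds
F1 | step 16 | tetraformate from 19 (four formyl groups replaced by formyloxy; ring C acetals kept) | COc1cc(Oc2c(OC=O)cc(OC)c(-c3c(OC)cc(OC)cc3OC)c2OC=O)c(Oc2cc(C(OC)OC)c(F)c(C(OC)OC)c2)c(Oc2c(OC=O)cc(OC)c(-c3c(OC)cc(OC)cc3OC)c2OC=O)c1
F2 | step 16 | tetraphenol from F1 | COc1cc(Oc2c(O)cc(OC)c(-c3c(OC)cc(OC)cc3OC)c2O)c(Oc2cc(C(OC)OC)c(F)c(C(OC)OC)c2)c(Oc2c(O)cc(OC)c(-c3c(OC)cc(OC)cc3OC)c2O)c1
F3 | step 16 | tetramethyl ether of F2 | COc1cc(Oc2c(OC)cc(OC)c(-c3c(OC)cc(OC)cc3OC)c2OC)c(Oc2cc(C(OC)OC)c(F)c(C(OC)OC)c2)c(Oc2c(OC)cc(OC)c(-c3c(OC)cc(OC)cc3OC)c2OC)c1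
F4 | step 16 | ring C fluoro dialdehyde from F3 | COc1cc(Oc2c(OC)cc(OC)c(-c3c(OC)cc(OC)cc3OC)c2OC)c(Oc2cc(C=O)c(F)c(C=O)c2)c(Oc2c(OC)cc(OC)c(-c3c(OC)cc(OC)cc3OC)c2OC)c1
F5 | step 16 | tetra-aldehyde decamer (formyl groups on rings C and I; twenty methyl ethers) | COc1cc(OC)cc(Oc2c(Oc3c(C=O)cc(Oc4c(Oc5c(OC)cc(OC)c(-c6c(OC)cc(OC)cc6OC)c5OC)cc(OC)cc4Oc4c(OC)cc(OC)c(-c5c(OC)cc(OC)cc5OC)c4OC)cc3C=O)cc(OC)cc2Oc2c(C=O)cc(OC)c(-c3c(OC)cc(OC)cc3OC)c2C=O)c1
F6 | step 16 | tetraformate from F5 | COc1cc(OC)cc(Oc2c(Oc3c(OC=O)cc(Oc4c(Oc5c(OC)cc(OC)c(-c6c(OC)cc(OC)cc6OC)c5OC)cc(OC)cc4Oc4c(OC)cc(OC)c(-c5c(OC)cc(OC)cc5OC)c4OC)cc3OC=O)cc(OC)cc2Oc2c(OC=O)cc(OC)c(-c3c(OC)cc(OC)cc3OC)c2OC=O)c1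
F7 | step 16 | tetraphenol icosamethyl ether from F6 | COc1cc(OC)cc(Oc2c(Oc3c(O)cc(Oc4c(Oc5c(OC)cc(OC)c(-c6c(OC)cc(OC)cc6OC)c5OC)cc(OC)cc4Oc4c(OC)cc(OC)c(-c5c(OC)cc(OC)cc5OC)c4OC)cc3O)cc(OC)cc2Oc2c(O)cc(OC)c(-c3c(OC)cc(OC)cc3OC)c2O)c1
F8 | step 4 | 2,4,6-trimethoxyphenyllithium | COc1cc(OC)c([Li])c(OC)c1
F9 | step 4 | (2,4,6-trimethoxyphenyl)zinc chloride | COc1cc(OC)c([Zn]Cl)c(OC)c1
F10 | step 15 | hexa-aldehyde phenol (24 arylated once by 20; rings A to H, free hydroxyl on ring B) | COc1cc(OC)cc(Oc2c(O)cc(OC)cc2Oc2c(C=O)cc(Oc3c(Oc4c(C=O)cc(OC)c(-c5c(OC)cc(OC)cc5OC)c4C=O)cc(OC)cc3Oc3c(C=O)cc(OC)c(-c4c(OC)cc(OC)cc4OC)c3C=O)cc2C=O)c1
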